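## Retrosynthetic overview

1. Guajadial D is opened at the spiro-dihydropyran: a late three-component Knoevenagel/hetero-Diels–Alder union of a C15 cadinane-type diene, 2,4-diformylphloroglucinol and benzaldehyde.
2. The diene comes from a bicyclic enone: exocyclic methylene by Cope elimination of a Mannich amine, ring alkene by formate reduction of an enol triflate, isopropyl by conjugate addition.
3. The bicyclic enone comes from an enantioselective Diels–Alder reaction of cyclohex-2-enone (ring B) with a 1-silyloxypenta-1,3-diene (forms ring A, sets the trans ring-fusion-H/methyl pair), then hydrogenation and β-elimination.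
4. The dialdehyde comes from phloroglucinol (Vilsmeier), itself from resorcinol by meta C–H borylation/oxidation.
5. Ring order: ring B (bought) → ring A ([4+2]) → arene (bought, then functionalised) → dihydropyran ring (last).

Assumption: names use the naphthalene locants of each compound; the CH2NMe2-bearing carbon of 8–12 is an epimer mixture that is erased in step 8 and is left undefined in the SMILES, as is the exocyclic C=C geometry of 22.

## Route

Step 1
Reactants: 1 (E)-pent-2-enal
Product: 2 (1E,3E)-1-[(tert-butyldimethylsilyl)oxy]penta-1,3-diene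
Conditions: TBSOTf, Et3N, Et2O, 0 °C → rt
Reagents that add atoms: tert-butyldimethylsilyl trifluoromethanesulfonate, CC(C)(C)[Si](C)(C)OS(=O)(=O)C(F)(F)F
Why: γ-Deprotonation/O-silylation of the enal (silyl dienol ether formation) gives mainly the (1E,3E) diene, the only isomer that reacts in step 2; no stereocentre is formed.

Step 2
Reactants: 2 (1E,3E)-1-[(tert-butyldimethylsilyl)oxy]penta-1,3-diene; 3 cyclohex-2-en-1-one
Product: 4 (4aR,5R,8S,8aR)-8-[(tert-butyldimethylsilyl)oxy]-5-methyl-3,4,4a,5,8,8a-hexahydronaphthalen-1(2H)-one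
Conditions: (S)-B-(o-tolyl) oxazaborolidine of (S)-α,α-diphenylprolinol·Tf2NH (20 mol%), CH2Cl2, −78 → −40 °C; Et3N quench
Reagents that add atoms: none
Why: Lewis-acid-catalysed endo Diels–Alder reaction in which the silyloxy terminus bonds to the enone α-carbon and the methyl terminus to the β-carbon; the endo transition state puts methyl and OTBS cis to the ring-B bonds (cis fusion, C5-methyl cis to the C4a–C4 bond), and the chiral oxazaborolidinium shields one enone face (α-si attack expected for the (S)-catalyst by analogy with its acrylate reactions) to give the 4aR,5R series.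

Step 3
Reactants: 4 (4aR,5R,8S,8aR)-8-[(tert-butyldimethylsilyl)oxy]-5-methyl-3,4,4a,5,8,8a-hexahydronaphthalen-1(2H)-one
Product: 5 (4aR,5R,8S,8aR)-8-[(tert-butyldimethylsilyl)oxy]-5-methyl-3,4,4a,5,6,7,8,8a-octahydronaphthalen-1(2H)-one
Conditions: H2 (3 atm), RhCl(PPh3)3 (5 mol%), benzene, rt
Reagents that add atoms: none
Why: Homogeneous catalytic hydrogenation saturates the cis-disubstituted ring alkene without double-bond migration or allylic C–O hydrogenolysis, so the C5 methyl centre is untouched.

Step 4
Reactants: 5 (4aR,5R,8S,8aR)-8-[(tert-butyldimethylsilyl)oxy]-5-methyl-3,4,4a,5,6,7,8,8a-octahydronaphthalen-1(2H)-one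
Product: 6 (4aR,5R)-5-methyl-3,4,4a,5,6,7-hexahydronaphthalen-1(2H)-one
Conditions: p-TsOH·H2O (20 mol%), benzene, 60 °C
Reagents that add atoms: none
Why: Acid-catalysed β-elimination of the silanol from the β-silyloxy ketone gives the conjugated enone (C8=C8a); C4a and C5 are not enolisable and keep their configuration.

Step 5
Reactants: 6 (4aR,5R)-5-methyl-3,4,4a,5,6,7-hexahydronaphthalen-1(2H)-one
Product: 8 (4aR,5R)-2-[(dimethylamino)methyl]-5-methyl-3,4,4a,5,6,7-hexahydronaphthalen-1(2H)-one (C2 epimers), via lithium dienolate 7 (not isolated)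
Conditions: LiN(iPr)2, THF, −78 °C; then CH2=NMe2+ I− (Eschenmoser's salt), −78 → 0 °C
Reagents that add atoms: N,N-dimethylmethyleneiminium iodide (Eschenmoser's salt), C=[N+](C)C.[I-]
Why: Kinetic α′-deprotonation gives the cross-conjugated enolate, which undergoes a Mannich reaction with the iminium salt; the new C2 centre is formed unselectively and is removed in step 8.

Step 6
Reactants: 8 (4aR,5R)-2-[(dimethylamino)methyl]-5-methyl-3,4,4a,5,6,7-hexahydronaphthalen-1(2H)-one (C2 epimers)
Product: 10 (4aR,5R,8S)-2-[(dimethylamino)methyl]-5-methyl-8-(propan-2-yl)-2,3,4,4a,5,6,7,8-octahydronaphthalen-1-yl trifluoromethanesulfonate, via chloromagnesium enolate 9 (not isolated)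
Conditions: i-PrMgCl, CuBr·SMe2 (10 mol%), THF, −78 → −40 °C; then Comins' reagent, DMPU, −78 °C → rt
Reagents that add atoms: isopropylmagnesium chloride, CC(C)[Mg]Cl; N-(5-chloropyridin-2-yl)-bis(trifluoromethanesulfonyl)imide (Comins' reagent), FC(F)(F)S(=O)(=O)N(c1ccc(Cl)cn1)S(=O)(=O)C(F)(F)F
Why: Copper-catalysed conjugate addition followed by enolate O-triflation; the isopropyl group enters C8 axially (chair-like transition state of the ring-A half-chair) on the face opposite the axial C5 methyl and the C4a–C4 bond, giving 8S, and the enolate exists only towards C8a so the triflate fixes the future ring alkene.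

Step 7
Reactants: 10 (4aR,5R,8S)-2-[(dimethylamino)methyl]-5-methyl-8-(propan-2-yl)-2,3,4,4a,5,6,7,8-octahydronaphthalen-1-yl trifluoromethanesulfonate
Product: 11 1-[(4aR,5R,8S)-5-methyl-8-(propan-2-yl)-2,3,4,4a,5,6,7,8-octahydronaphthalen-2-yl]-N,N-dimethylmethanamine
Conditions: Pd(OAc)2 (5 mol%), PPh3 (10 mol%), HCO2H, n-Bu3N, DMF, 60 °C
Reagents that add atoms: none
Why: Palladium-catalysed formate reduction of the enol triflate (oxidative addition to zerovalent palladium, formate-to-hydride exchange, reductive elimination) replaces OTf by H without moving the C1=C8a double bond or touching a stereocentre.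

Step 8
Reactants: 11 1-[(4aR,5R,8S)-5-methyl-8-(propan-2-yl)-2,3,4,4a,5,6,7,8-octahydronaphthalen-2-yl]-N,N-dimethylmethanamine
Product: 13 (1S,4R,4aR)-4-methyl-7-methylidene-1-(propan-2-yl)-1,2,3,4,4a,5,6,7-octahydronaphthalene, via amine N-oxide 12 (not isolated)
Conditions: mCPBA (1.0 equiv), CH2Cl2, −20 °C; filtration through basic alumina; then toluene, 90 °C
Reagents that add atoms: none
Why: Cope elimination: the N-oxide undergoes syn β-elimination through a five-membered transition state, and the only β-hydrogen is the allylic ring C–H, so the exocyclic methylene of the conjugated diene forms regiospecifically under neutral conditions with no epimerisation.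

Step 9
Reactants: 14 resorcinol
Product: 15 1,3-dimethoxybenzene
Conditions: MeI, K2CO3, acetone, reflux
Reagents that add atoms: iodomethane, CI
Why: Williamson O-methylation protects both phenols so that the next step is purely sterically controlled.

Step 10
Reactants: 15 1,3-dimethoxybenzene
Product: 16 2-(3,5-dimethoxyphenyl)-4,4,5,5-tetramethyl-1,3,2-dioxaborolane
Conditions: [Ir(OMe)(cod)]2 (1.5 mol%), 4,4'-di-tert-butyl-2,2'-bipyridine (3 mol%), B2pin2 (1.0 equiv), THF, 80 °C
Reagents that add atoms: bis(pinacolato)diboron, CC1(C)OB(OC1(C)C)B1OC(C)(C)C(C)(C)O1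
Why: Iridium-catalysed aromatic C–H borylation is sterically governed and takes the only C–H that is not ortho to a methoxy group (C5).

Step 11
Reactants: 16 2-(3,5-dimethoxyphenyl)-4,4,5,5-tetramethyl-1,3,2-dioxaborolane
Product: 17 3,5-dimethoxyphenol
Conditions: Oxone (2KHSO5·KHSO4·K2SO4), acetone/H2O, rt
Reagents that add atoms: potassium peroxymonosulfate (active component of Oxone), [K+].[O-]S(=O)(=O)OO
Why: Oxidative ipso-hydroxylation of the aryl boronate (1,2-aryl shift from boron to peroxide oxygen, then hydrolysis) installs the third oxygen.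

Step 12
Reactants: 17 3,5-dimethoxyphenol
Product: 18 benzene-1,3,5-triol (phloroglucinol)
Conditions: BBr3 (4 equiv), CH2Cl2, −78 °C → rt; then H2O, 0 °C
Reagents that add atoms: none
Why: Lewis-acid-mediated aryl methyl ether cleavage (bromide attacks the O-methyl of the boron-complexed ether) frees both phenols.

Step 13
Reactants: 18 benzene-1,3,5-triol (phloroglucinol)
Product: 20 2,4,6-trihydroxybenzene-1,3-dicarbaldehyde, via bis-iminium salt 19 (not isolated)
Conditions: POCl3 (2.2 equiv), DMF (2.2 equiv), EtOAc, 0 °C → rt; then H2O, 50 °C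
Reagents that add atoms: N,N-dimethylformamide, CN(C)C=O; water, O
Why: Double Vilsmeier–Haack formylation of the very electron-rich triol stops at the dialdehyde because each formyl group deactivates the ring; hydrolysis of the iminium salts releases the aldehydes.

Step 14
Reactants: 13 (1S,4R,4aR)-4-methyl-7-methylidene-1-(propan-2-yl)-1,2,3,4,4a,5,6,7-octahydronaphthalene; 20 2,4,6-trihydroxybenzene-1,3-dicarbaldehyde; 21 benzaldehyde
Product: 23 Guajadial D, via o-quinone methide 22 (not isolated)
Conditions: H2O, sealed tube, 100 °C, 12 h; preparative HPLC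
Reagents that add atoms: none
Why: Knoevenagel condensation of 20 with 21 gives the o-quinone methide, which adds as an electron-poor heterodiene to the terminal exocyclic alkene of 13 (oxygen to the more substituted carbon) in a hetero-Diels–Alder reaction; approach on the ring-B face away from the axial isopropyl group with ring A exo sets the spiro and benzylic centres of 23, and minor diastereomers are removed by HPLC.

## Compound list

1 | (E)-pent-2-enal | CC/C=C/C=O | starting material
2 | (1E,3E)-1-[(tert-butyldimethylsilyl)oxy]penta-1,3-diene | C/C=C/C=C/O[Si](C)(C)C(C)(C)C | intermediate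
3 | cyclohex-2-en-1-one | O=C1C=CCCC1 | starting material
4 | (4aR,5R,8S,8aR)-8-[(tert-butyldimethylsilyl)oxy]-5-methyl-3,4,4a,5,8,8a-hexahydronaphthalen-1(2H)-one | C[C@@H]1C=C[C@H](O[Si](C)(C)C(C)(C)C)[C@@H]2C(=O)CCC[C@H]12 | intermediate
5 | (4aR,5R,8S,8aR)-8-[(tert-butyldimethylsilyl)oxy]-5-methyl-3,4,4a,5,6,7,8,8a-octahydronaphthalen-1(2H)-one | C[C@@H]1CC[C@H](O[Si](C)(C)C(C)(C)C)[C@@H]2C(=O)CCC[C@H]12 | intermediate
6 | (4aR,5R)-5-methyl-3,4,4a,5,6,7-hexahydronaphthalen-1(2H)-one | C[C@@H]1CCC=C2C(=O)CCC[C@H]12 | intermediate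
7 | lithium dienolate of 6 (O–Li on C1, C1=C2 and C8=C8a) | C[C@@H]1CCC=C2C(O[Li])=CCC[C@H]12 | intermediate (not isolated)
8 | (4aR,5R)-2-[(dimethylamino)methyl]-5-methyl-3,4,4a,5,6,7-hexahydronaphthalen-1(2H)-one (C2 epimers) | C[C@@H]1CCC=C2C(=O)C(CN(C)C)CC[C@H]12 | intermediate
9 | chloromagnesium (4aR,5R,8S)-2-[(dimethylamino)methyl]-5-methyl-8-(propan-2-yl)-2,3,4,4a,5,6,7,8-octahydronaphthalen-1-olate | CC(C)[C@@H]1CC[C@@H](C)[C@H]2CCC(CN(C)C)C(O[Mg]Cl)=C12 | intermediate (not isolated)
10 | (4aR,5R,8S)-2-[(dimethylamino)methyl]-5-methyl-8-(propan-2-yl)-2,3,4,4a,5,6,7,8-octahydronaphthalen-1-yl trifluoromethanesulfonate | CC(C)[C@@H]1CC[C@@H](C)[C@H]2CCC(CN(C)C)C(OS(=O)(=O)C(F)(F)F)=C12 | intermediate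
11 | 1-[(4aR,5R,8S)-5-methyl-8-(propan-2-yl)-2,3,4,4a,5,6,7,8-octahydronaphthalen-2-yl]-N,N-dimethylmethanamine | CC(C)[C@@H]1CC[C@@H](C)[C@H]2CCC(CN(C)C)C=C12 | intermediate
12 | N-oxide of 11 | CC(C)[C@@H]1CC[C@@H](C)[C@H]2CCC(C[N+](C)(C)[O-])C=C12 | intermediate (not isolated)
13 | (1S,4R,4aR)-4-methyl-7-methylidene-1-(propan-2-yl)-1,2,3,4,4a,5,6,7-octahydronaphthalene | CC(C)[C@@H]1CC[C@@H](C)[C@H]2CCC(=C)C=C12 | intermediate
14 | resorcinol (benzene-1,3-diol) | Oc1cccc(O)c1 | starting material
15 | 1,3-dimethoxybenzene | COc1cccc(OC)c1 | intermediate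
16 | 2-(3,5-dimethoxyphenyl)-4,4,5,5-tetramethyl-1,3,2-dioxaborolane | COc1cc(OC)cc(c1)B1OC(C)(C)C(C)(C)O1 | intermediate
17 | 3,5-dimethoxyphenol | COc1cc(O)cc(OC)c1 | intermediate
18 | benzene-1,3,5-triol (phloroglucinol) | Oc1cc(O)cc(O)c1 | intermediate
19 | (2,4,6-trihydroxy-1,3-phenylene)bis(N,N-dimethylmethaniminium) dichloride | C[N+](C)=Cc1c(O)cc(O)c(C=[N+](C)C)c1O.[Cl-].[Cl-] | intermediate (not isolated)
20 | 2,4,6-trihydroxybenzene-1,3-dicarbaldehyde | O=Cc1c(O)cc(O)c(C=O)c1O | intermediate
21 | benzaldehyde | O=Cc1ccccc1 | starting material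
22 | 5-benzylidene-2,4-dihydroxy-6-oxocyclohexa-1,3-diene-1,3-dicarbaldehyde (o-quinone methide) | O=CC1=C(O)C(C=O)=C(O)C(=Cc2ccccc2)C1=O | intermediate (not isolated)
23 | Guajadial D | CC(C)[C@@H]1CC[C@@H](C)[C@H]2CC[C@@]3(C=C12)C[C@@H](c1ccccc1)c1c(O)c(C=O)c(O)c(C=O)c1O3 | target

## Step count and risks

Total steps: 14.
Longest linear sequence: 9 (steps 1–8, then step 14); the arene branch is steps 9–13.

Steps most likely to fail:

**Step 2 (catalytic asymmetric Diels–Alder).** Cyclohexenone is a weak dienophile, the silyl dienol ether can divert into Mukaiyama–Michael chemistry, and the absolute sense assigned to the (S)-catalyst rests on analogy. The absolute configuration of 6 must be checked before scale-up (the mirror-image catalyst is used if the sense is reversed). The fallback sets out from 3 and returns at 6. Enone 3 is brominated and dehydrobrominated in one pot (Br2, then Et3N, CH2Cl2, 0 °C) through trans-2,3-dibromocyclohexan-1-one F1 to 2-bromocyclohex-2-en-1-one F2. F2 is a far better dienophile, and the α-halogen fixes the catalyst-binding geometry. Its endo cycloaddition with 2 under the B-(o-tolyl) oxazaborolidinium catalyst (enantiomer selected for the required 4aR,5R configuration with this dienophile) gives (4aR,5R,8S,8aS)-8a-bromo-8-[(tert-butyldimethylsilyl)oxy]-5-methyl-3,4,4a,5,8,8a-hexahydronaphthalen-1(2H)-one F3. Hydrogenation (H2, RhCl(PPh3)3) gives the saturated bromo ketone (4aR,5R,8S,8aS)-8a-bromo-8-[(tert-butyldimethylsilyl)oxy]-5-methyl-3,4,4a,5,6,7,8,8a-octahydronaphthalen-1(2H)-one F4. Zn dust in AcOH/THF then forms the zinc enolate, which expels the β-silanolate (Boord-type reductive elimination) to give 6 directly. Any simply debrominated 5 is converted by step 4.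

**Step 6 (conjugate addition with in-flask triflation).** The risks are an insufficient facial preference at C8 and sluggish O-triflation of a hindered magnesium enolate next to a basic amine. The fallback sets out from 6 and returns at 13; it separates C–C bond formation from enol triflate formation and drops the amine. Copper-catalysed i-PrMgCl addition to 6 with aqueous NH4Cl quench gives (4aR,5R,8S)-5-methyl-8-(propan-2-yl)-3,4,4a,5,6,7,8,8a-octahydronaphthalen-1(2H)-one F5, where any C8 epimer can be removed by chromatography. α-Methylenation at the only α-CH2 ((CH2O)n, N-methylanilinium trifluoroacetate, THF, 65 °C) gives (4aR,5R,8S)-5-methyl-2-methylidene-8-(propan-2-yl)-3,4,4a,5,6,7,8,8a-octahydronaphthalen-1(2H)-one F6. Tf2O with 2,6-di-tert-butyl-4-methylpyridine (or KN(SiMe3)2/PhNTf2) enolises the one remaining α-hydrogen to the 2-triflyloxy-1,3-diene (4aR,5R,8S)-5-methyl-2-methylidene-8-(propan-2-yl)-2,3,4,4a,5,6,7,8-octahydronaphthalen-1-yl trifluoromethanesulfonate F7. The Pd(OAc)2/PPh3/HCO2H/n-Bu3N reduction of step 7 then gives 13.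

**Step 14 (three-component coupling).** At 100 °C the o-quinone methide can also give ene/Michael adducts, 13 can isomerise, and face and endo/exo selectivity may be modest. The fallback sets out from 20 (with 21) and returns at 23; it moves quinone methide generation to low temperature. Compounds 20 and 21 are condensed with sodium p-toluenesulfinate in aqueous HCO2H to give the stable precursor 2,4,6-trihydroxy-5-[(4-methylbenzenesulfonyl)(phenyl)methyl]benzene-1,3-dicarbaldehyde F8. Mild base (K2CO3, CH2Cl2, 0–25 °C), optionally with a chiral phosphoric acid to reinforce facial control, then releases 22 in the presence of 13, and cycloaddition gives 23.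

## Further compounds

F1 | step 2 | trans-2,3-dibromocyclohexan-1-one (racemic, not isolated) | O=C1CCCC(Br)C1Br
F2 | step 2 | 2-bromocyclohex-2-en-1-one | O=C1CCCC=C1Br
F3 | step 2 | (4aR,5R,8S,8aS)-8a-bromo-8-[(tert-butyldimethylsilyl)oxy]-5-methyl-3,4,4a,5,8,8a-hexahydronaphthalen-1(2H)-one | C[C@@H]1C=C[C@H](O[Si](C)(C)C(C)(C)C)[C@]2(Br)C(=O)CCC[C@H]12
F4 | step 2 | (4aR,5R,8S,8aS)-8a-bromo-8-[(tert-butyldimethylsilyl)oxy]-5-methyl-3,4,4a,5,6,7,8,8a-octahydronaphthalen-1(2H)-one | C[C@@H]1CC[C@H](O[Si](C)(C)C(C)(C)C)[C@]2(Br)C(=O)CCC[C@H]12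
F5 | step 6 | (4aR,5R,8S)-5-methyl-8-(propan-2-yl)-3,4,4a,5,6,7,8,8a-octahydronaphthalen-1(2H)-one (8a epimers) | CC(C)[C@@H]1CC[C@@H](C)[C@H]2CCCC(=O)C12
F6 | step 6 | (4aR,5R,8S)-5-methyl-2-methylidene-8-(propan-2-yl)-3,4,4a,5,6,7,8,8a-octahydronaphthalen-1(2H)-one (8a epimers) | CC(C)[C@@H]1CC[C@@H](C)[C@H]2CCC(=C)C(=O)C12
F7 | step 6 | (4aR,5R,8S)-5-methyl-2-methylidene-8-(propan-2-yl)-2,3,4,4a,5,6,7,8-octahydronaphthalen-1-yl trifluoromethanesulfonate | CC(C)[C@@H]1CC[C@@H](C)[C@H]2CCC(=C)C(OS(=O)(=O)C(F)(F)F)=C12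
F8 | step 14 | 2,4,6-trihydroxy-5-[(4-methylbenzenesulfonyl)(phenyl)methyl]benzene-1,3-dicarbaldehyde (racemic) | Cc1ccc(cc1)S(=O)(=O)C(c1ccccc1)c1c(O)c(C=O)c(O)c(C=O)c1O
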